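Take the ratio of Thursday's loading of Q to Tuesday's, 5.33, and hold it against the ratio of their J at 10.0 min, 1.50: the ratio of loadings is larger than the ratio of J, and G starts as a solid, so at high loading look for a pace set by the solid.

all flasks: G 21 mM
- Monday's: Q 6.1 × 10⁻⁴ mol%; run made earlier
- Tuesday's: Q 0.003 mol%; run made earlier
- Thursday's: Q 0.016 mol%; run made earlier
- noon: Q 5.0 × 10⁻⁴ mol%; time 20 min
- autumn: Q 0.0015 mol%; time 20 min
- dawn: Q 0.005 mol%; time 20 min
- winter: Q 0.015 mol%; time 20 min

| run | time / min | J / % |
|---|---|---|
| Monday's | 0.833 | 0.3 |
| Monday's | 1.50 | 0.1 |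
| Monday's | 3.00 | 0.8 |
| Monday's | 5.00 | 2.3 |
| Monday's | 10.0 | 5.0 |
| Tuesday's | 0.833 | 1.3 |
| Tuesday's | 1.50 | 1.4 |
| Tuesday's | 3.00 | 4.9 |
| Tuesday's | 5.00 | 8.5 |
| Tuesday's | 10.0 | 18.9 |
| Thursday's | 2.00 | 4.3 |
| Thursday's | 4.00 | 10.9 |
| Thursday's | 6.00 | 16.7 |
| Thursday's | 8.00 | 21.9 |
| Thursday's | 10.0 | 28.4 |

(standard deviation of a reading: 0.5 percentage points)

- as a solid, counted per litre of solution: G
- the earlier runs were read with a standard deviation of 0.5 percentage points
- at the start none of G is in solution
- "hardly changes" means that all values lie within two and a half points (for a concentration: within two and a half percent of the largest)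

- amount of J at the end, in percent of the G charged for noon, autumn, dawn, winter, in this order
- the course of these numbers from the first flask to the last (hardly changes / falls all the way / rises all the way / falls, then rises / rises, then falls)

Go through the given numbers for what an error would cost. The charge of G is 21 mM in each run and flask, and J is counted in percent of it, so leave it aside. The low end rests on Monday's last reading: scaled by loading and time to noon, it gives 8.20%, but the scatter of 0.5 percentage points is 10.0% of that reading. The high end rests on Thursday's last reading, where the same scatter is a smaller share, 1.76%, so that is the number to build on.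

Replace Thursday's curve by its mean. The emptying time, the time the whole charge of G would take to become J at that mean pace, is 35.2 min. Read it as a supply ceiling, a rate-limiting step in the usual term. Check the error: the chord from 4.00 min to 10.0 min gives 34.3 min, shorter than the mean. Over 20 min the ceiling is therefore 56.8% by the mean and 58.3% by the chord, which is my reckoning for winter.

The forecast gives 8.5%, 20%, 45% and 55%, so the course rises all the way, holding that “at high loading the supply of dissolved G from the solid caps the rate”. Its winter lies below my reckoning.

The flasks give 9.83%, 27.2%, 53.5% and 58.4%, so the course rises all the way.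

    D + Q ⇌ L (K = 2100 M⁻¹, k = 82000 M⁻¹ s⁻¹)
    L → Q + J (k = 23.0 s⁻¹)
    G ⇌ D, rate k3*(cs3 - [D]) while solid is left; crystals form when [D] > cs3 (solubility = 21.0 mM, k = 5.00 × 10⁻⁴ s⁻¹)
    Q ⇌ E (K = 0.660, k = 0.00360 s⁻¹)

Against 56.8%, winter reaches 1.03 of the ceiling, dawn 0.942 and noon 0.173. At 8.84 min noon makes D, the dissolved G, 4.64 times faster than it uses it up, each step taken net, and noon ends with 37.5% of D, more than winter's 1.00%.

The readings come from a simulation for an exercise; noise was put on by code.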